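**Retrosynthetic overview**

- Ring C is the only ring that has to be made. It rests on two features: C4 is a lone carbonyl carbon held between C4a of ring A and C3, and O1–C2 is the enol-ether bond of the γ-pyrone. Ring C therefore opens at C4a–C4, C4–C3 and O1–C2 to an o-iodophenol (ring A with the C8 chain already in place), carbon monoxide and the ring-B arylacetylene.
- The 3-OH is added after ring closure by C3 lithiation, borylation and oxidation; the MOM and silyl groups are removed last under non-protic or buffered conditions.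
- The iodophenol comes from phloroglucinol: two MOM ethers, an O-carbamate on the future O1, and two carbamate-directed ortho-metalations. The C8–CH2 bond is made by a B-alkyl Suzuki coupling rather than by alkylating the ortho-lithiated carbamate.
- The side-chain stereocentre is set by an Evans deconjugative alkylation with prenyl bromide; epoxidation and hydride opening turn the prenyl group into the tertiary alcohol.
- Order of ring formation: rings A and B are bought, ring C is closed in the carbonylative step.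

Key step: step 15

Remark: epoxide 8 is carried as a mixture of its two oxirane epimers, because that carbon becomes CH2 in step 4. The side-chain centre is (S) by CIP in 7–11 and (R) once bonded to the arene; only the priorities change, not the spatial arrangement.

**Side chain**

Step 1
Reactants: 1 (S)-4-benzyloxazolidin-2-one; 2 3-methylbut-2-enoyl chloride
Product: 4 (S)-4-benzyl-3-(3-methylbut-2-enoyl)oxazolidin-2-one, via lithium oxazolidinide 3 (not isolated)
Conditions: n-BuLi, THF, −78 °C; then 2, −78 → 0 °C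
Reagents that add atoms: none
Why: N-acylation of a lithiated oxazolidinone with an acid chloride is the standard entry to Evans imides, and the low temperature avoids deconjugation of the senecioyl group.

Step 2
Reactants: 4 (S)-4-benzyl-3-(3-methylbut-2-enoyl)oxazolidin-2-one; 5 1-bromo-3-methylbut-2-ene (prenyl bromide)
Product: 7 (4S)-4-benzyl-3-[(2S)-5-methyl-2-(prop-1-en-2-yl)hex-4-enoyl]oxazolidin-2-one, via sodium dienolate 6 (not isolated)
Conditions: NaHMDS, THF, −78 °C; then 5, −78 → −40 °C
Reagents that add atoms: none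
Why: Evans deconjugative α-alkylation: γ-deprotonation gives the chelated Z(O)-dienolate, prenyl bromide attacks Cα on the face opposite the C4 benzyl group, and this sets the (2S) centre and leaves the β,γ-alkene as the isopropenyl group.

Step 3
Reactants: 7 (4S)-4-benzyl-3-[(2S)-5-methyl-2-(prop-1-en-2-yl)hex-4-enoyl]oxazolidin-2-one
Product: 8 (4S)-4-benzyl-3-[(2S)-2-[(3,3-dimethyloxiran-2-yl)methyl]-3-methylbut-3-enoyl]oxazolidin-2-one (both oxirane epimers)
Conditions: mCPBA (1.05 equiv), NaHCO3, CH2Cl2, −20 → 0 °C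
Reagents that add atoms: 3-chloroperoxybenzoic acid (mCPBA), O=C(OO)c1cccc(Cl)c1
Why: Prilezhaev epoxidation should be faster at the electron-rich trisubstituted prenyl alkene than at the 1,1-disubstituted isopropenyl alkene (the preference that gives limonene 1,2-oxide), and the new oxirane centre is erased in step 4.

Step 4
Reactants: 8 (4S)-4-benzyl-3-[(2S)-2-[(3,3-dimethyloxiran-2-yl)methyl]-3-methylbut-3-enoyl]oxazolidin-2-one
Product: 9 (2S)-5-methyl-2-(prop-1-en-2-yl)hexane-1,5-diol
Conditions: LiAlH4, THF, 0 → 50 °C; Rochelle salt work-up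
Reagents that add atoms: none
Why: Hydride reduction cleaves the imide to the primary alcohol with release of the auxiliary and opens the trisubstituted epoxide by SN2 attack at its less substituted carbon to give the tertiary alcohol, without touching the allylic stereocentre.

Step 5
Reactants: 9 (2S)-5-methyl-2-(prop-1-en-2-yl)hexane-1,5-diol
Product: 10 (5S)-6-iodo-2-methyl-5-(prop-1-en-2-yl)hexan-2-ol
Conditions: I2, PPh3, imidazole, CH2Cl2, 0 °C → rt
Reagents that add atoms: iodine, II
Why: Appel-type iodination converts the primary alcohol by SN2 displacement of its alkoxyphosphonium salt, while the hindered tertiary alcohol should not react at this temperature.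

Step 6
Reactants: 10 (5S)-6-iodo-2-methyl-5-(prop-1-en-2-yl)hexan-2-ol
Product: 11 triethyl{[(5S)-6-iodo-2-methyl-5-(prop-1-en-2-yl)hexan-2-yl]oxy}silane
Conditions: TESOTf, 2,6-lutidine, CH2Cl2, −78 → 0 °C
Reagents that add atoms: triethylsilyl trifluoromethanesulfonate, CC[Si](CC)(CC)OS(=O)(=O)C(F)(F)F
Why: Silyl triflate with 2,6-lutidine is the usual silylation of a tertiary alcohol, and the TES ether masks the acidic OH for the organolithium steps.

**Ring A**

Step 7
Reactants: 12 phloroglucinol
Product: 13 3,5-bis(methoxymethoxy)phenol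
Conditions: MOMCl (2.0 equiv), i-Pr2NEt, DMF, 0 °C → rt; chromatography, mono- and tris-ethers recycled
Reagents that add atoms: chloromethyl methyl ether, COCCl
Why: Williamson-type O-alkylation of the symmetric triol with two equivalents of MOMCl should give the bis-ether as the main component of a separable statistical mixture.

Step 8
Reactants: 13 3,5-bis(methoxymethoxy)phenol
Product: 14 3,5-bis(methoxymethoxy)phenyl N,N-diethylcarbamate
Conditions: ClCONEt2, K2CO3, MeCN, reflux
Reagents that add atoms: N,N-diethylcarbamoyl chloride, CCN(CC)C(Cl)=O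
Why: O-carbamoylation of the phenoxide places the strongest oxygen-based directed-metalation group on the oxygen that becomes O1.

Step 9
Reactants: 14 3,5-bis(methoxymethoxy)phenyl N,N-diethylcarbamate
Product: 16 2-iodo-3,5-bis(methoxymethoxy)phenyl N,N-diethylcarbamate, via aryllithium 15 (not isolated)
Conditions: s-BuLi, TMEDA, THF, −78 °C; then I2, −78 °C
Reagents that add atoms: iodine, II
Why: Directed ortho-metalation: carbamate-complexed s-BuLi should remove the proton between OCONEt2 and OMOM, the aryllithium does not undergo anionic Fries rearrangement at −78 °C, and iodine quenches it to the aryl iodide.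

Step 10
Reactants: 11 triethyl{[(5S)-6-iodo-2-methyl-5-(prop-1-en-2-yl)hexan-2-yl]oxy}silane; 16 2-iodo-3,5-bis(methoxymethoxy)phenyl N,N-diethylcarbamate
Product: 19 3,5-bis(methoxymethoxy)-2-{(2R)-5-methyl-2-(prop-1-en-2-yl)-5-[(triethylsilyl)oxy]hexyl}phenyl N,N-diethylcarbamate, via alkyllithium 17 (not isolated), via lithium alkyl(methoxy)-9-BBN borate 18 (not isolated)
Conditions: 11, t-BuLi (2.1 equiv), Et2O, −78 °C; B-MeO-9-BBN, THF, −78 °C → rt; then 16, Pd(OAc)2/SPhos, aq K3PO4, DMF, 50 °C
Reagents that add atoms: none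
Why: B-alkyl Suzuki–Miyaura coupling through the 9-BBN ate complex (made by iodine–lithium exchange) joins the β-branched primary alkyl group to the hindered aryl iodide, which avoids warming the ortho-lithiated carbamate to the temperatures at which it rearranges; the stereocentre is not involved.

Step 11
Reactants: 19 3,5-bis(methoxymethoxy)-2-{(2R)-5-methyl-2-(prop-1-en-2-yl)-5-[(triethylsilyl)oxy]hexyl}phenyl N,N-diethylcarbamate
Product: 21 2-iodo-3,5-bis(methoxymethoxy)-6-{(2R)-5-methyl-2-(prop-1-en-2-yl)-5-[(triethylsilyl)oxy]hexyl}phenyl N,N-diethylcarbamate, via aryllithium 20 (not isolated)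
Conditions: s-BuLi, TMEDA, THF, −78 °C; then I2, −78 °C
Reagents that add atoms: iodine, II
Why: A second directed ortho-metalation should take the one remaining proton flanked by the carbamate and a MOM ether, in preference to the position between the two MOM ethers and to lateral benzylic deprotonation, and iodination fixes the halogen next to the future O1.

Step 12
Reactants: 21 2-iodo-3,5-bis(methoxymethoxy)-6-{(2R)-5-methyl-2-(prop-1-en-2-yl)-5-[(triethylsilyl)oxy]hexyl}phenyl N,N-diethylcarbamate
Product: 22 2-iodo-3,5-bis(methoxymethoxy)-6-{(2R)-5-methyl-2-(prop-1-en-2-yl)-5-[(triethylsilyl)oxy]hexyl}phenol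
Conditions: KOH, EtOH/H2O, 80 °C; then aq NH4Cl
Reagents that add atoms: none
Why: Alkaline hydrolysis of the N,N-diethylcarbamate (BAc2) frees the phenol, and the MOM acetals, aryl iodide, alkene and hindered tertiary silyl ether should tolerate hydroxide.

**Ring-B alkyne**

Step 13
Reactants: 23 2,4-dihydroxybenzaldehyde
Product: 24 2,4-bis(methoxymethoxy)benzaldehyde
Conditions: MOMCl (2.5 equiv), i-Pr2NEt, CH2Cl2, 0 °C → rt
Reagents that add atoms: chloromethyl methyl ether, COCCl
Why: Williamson-type MOM protection of both phenols, with excess reagent to overcome the hydrogen-bonded 2-OH.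

Step 14
Reactants: 24 2,4-bis(methoxymethoxy)benzaldehyde
Product: 25 1-ethynyl-2,4-bis(methoxymethoxy)benzene
Conditions: dimethyl (1-diazo-2-oxopropyl)phosphonate, K2CO3, MeOH, rt
Reagents that add atoms: dimethyl (1-diazo-2-oxopropyl)phosphonate, COP(=O)(OC)C(=[N+]=[N-])C(C)=O
Why: Ohira–Bestmann (Seyferth–Gilbert) homologation converts the aryl aldehyde into the terminal alkyne under mild carbonate conditions that leave MOM ethers intact.

**Ring C and endgame**

Step 15
Reactants: 22 2-iodo-3,5-bis(methoxymethoxy)-6-{(2R)-5-methyl-2-(prop-1-en-2-yl)-5-[(triethylsilyl)oxy]hexyl}phenol; 25 1-ethynyl-2,4-bis(methoxymethoxy)benzene; 26 carbon monoxide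
Product: 29 2-[2,4-bis(methoxymethoxy)phenyl]-5,7-bis(methoxymethoxy)-8-{(2R)-5-methyl-2-(prop-1-en-2-yl)-5-[(triethylsilyl)oxy]hexyl}-4H-chromen-4-one, via o-hydroxyaryl ynone 27 (not isolated), via enaminone 28 (not isolated)
Conditions: PdCl2(dppf) (5 mol %), CO (20 atm), Et2NH, 120 °C
Reagents that add atoms: none
Why: Pd(0) inserts into the C–I bond of 22, CO insertion gives an aroylpalladium(II) species, and amine-assisted, copper-free coupling with alkyne 25 (carbonylative Sonogashira) forms C4a–C4 and C4–C3 in ynone 27. Diethylamine adds reversibly to the ynone to give enaminone 28, and the ortho phenoxide then displaces the amine at C2, so ring C closes in the 6-endo mode (6-endo-trig addition–elimination, equivalent overall to 6-endo-dig attack on the ynone) and O1–C2 is formed. The closest known reaction type is the palladium-catalysed carbonylative annulation of o-iodophenols with terminal arylacetylenes to flavones in a secondary amine. No stereocentre is created, and the remote side-chain centre, the isopropenyl group and the tertiary silyl ether should be untouched under these basic, non-acidic conditions. The step needs three selectivities: ring-fusion regiochemistry, which is fixed because iodine sits next to the only free phenol while O5 and O7 are MOM ethers; 6-endo closure over 5-exo closure to the aurone, which the enaminone pathway in Et2NH secures; and carbonylative over direct coupling, which CO pressure and the absence of copper favour.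

Step 16
Reactants: 29 2-[2,4-bis(methoxymethoxy)phenyl]-5,7-bis(methoxymethoxy)-8-{(2R)-5-methyl-2-(prop-1-en-2-yl)-5-[(triethylsilyl)oxy]hexyl}-4H-chromen-4-one
Product: 32 2-[2,4-bis(methoxymethoxy)phenyl]-3-hydroxy-5,7-bis(methoxymethoxy)-8-{(2R)-5-methyl-2-(prop-1-en-2-yl)-5-[(triethylsilyl)oxy]hexyl}-4H-chromen-4-one, via 3-lithioflavone 30 (not isolated), via 3-boronate 31 (not isolated)
Conditions: LDA, THF, −78 °C; B(OMe)3, −78 → 0 °C; then 30% H2O2, aq NaHCO3, 0 °C
Reagents that add atoms: hydrogen peroxide, OO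
Why: LDA removes the C3 proton of flavones (it does not ortho-lithiate aryl MOM ethers), and borate trapping followed by peroxide oxidation of the C–B bond gives the flavonol without an electrophilic oxidant that would attack the isopropenyl group.

Step 17
Reactants: 32 2-[2,4-bis(methoxymethoxy)phenyl]-3-hydroxy-5,7-bis(methoxymethoxy)-8-{(2R)-5-methyl-2-(prop-1-en-2-yl)-5-[(triethylsilyl)oxy]hexyl}-4H-chromen-4-one
Product: 34 2-(2,4-dihydroxyphenyl)-3,5,7-trihydroxy-8-{(2R)-5-methyl-2-(prop-1-en-2-yl)-5-[(triethylsilyl)oxy]hexyl}-4H-chromen-4-one, via pentakis(trimethylsilyl) ether 33 (not isolated)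
Conditions: TMSOTf, 2,2′-bipyridyl, MeCN, 0 °C → rt; then H2O/THF, rt
Reagents that add atoms: none
Why: Silyl triflate/2,2′-bipyridyl cleavage of aryl MOM ethers runs through aryl silyl ethers under buffered, non-protic conditions, which avoids the strong acid that could cyclise the 7-OH onto the isopropenyl group; water then hydrolyses the aryl TMS ethers while the hindered tertiary TES ether should remain.

Step 18
Reactants: 34 2-(2,4-dihydroxyphenyl)-3,5,7-trihydroxy-8-{(2R)-5-methyl-2-(prop-1-en-2-yl)-5-[(triethylsilyl)oxy]hexyl}-4H-chromen-4-one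
Product: 35 kushenol G, 2-(2,4-dihydroxyphenyl)-3,5,7-trihydroxy-8-[(2R)-5-hydroxy-5-methyl-2-(prop-1-en-2-yl)hexyl]-4H-chromen-4-one
Conditions: HF·pyridine, pyridine/THF, 0 °C → rt
Reagents that add atoms: none
Why: Fluoride-driven desilylation with buffered HF·pyridine removes the tertiary TES ether without acid strong enough to protonate the 1,1-disubstituted alkene.

**Compound list**

1 | (S)-4-benzyloxazolidin-2-one | O=C1OC[C@H](Cc2ccccc2)N1 | starting material
2 | 3-methylbut-2-enoyl chloride | CC(C)=CC(=O)Cl | starting material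
3 | lithium salt of 1 (not isolated) | O=C1OC[C@H](Cc2ccccc2)N1[Li] | intermediate
4 | (S)-4-benzyl-3-(3-methylbut-2-enoyl)oxazolidin-2-one | CC(C)=CC(=O)N1[C@@H](Cc2ccccc2)COC1=O | intermediate
5 | 1-bromo-3-methylbut-2-ene | CC(C)=CCBr | starting material
6 | sodium Z(O)-dienolate of 4 (not isolated) | C=C(C)/C=C(\O[Na])N1[C@@H](Cc2ccccc2)COC1=O | intermediate
7 | (4S)-4-benzyl-3-[(2S)-5-methyl-2-(prop-1-en-2-yl)hex-4-enoyl]oxazolidin-2-one | C=C(C)[C@H](CC=C(C)C)C(=O)N1[C@@H](Cc2ccccc2)COC1=O | intermediate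
8 | (4S)-4-benzyl-3-[(2S)-2-[(3,3-dimethyloxiran-2-yl)methyl]-3-methylbut-3-enoyl]oxazolidin-2-one, both oxirane epimers | C=C(C)[C@H](CC1OC1(C)C)C(=O)N2[C@@H](Cc3ccccc3)COC2=O | intermediate
9 | (2S)-5-methyl-2-(prop-1-en-2-yl)hexane-1,5-diol | C=C(C)[C@H](CCC(C)(C)O)CO | intermediate
10 | (5S)-6-iodo-2-methyl-5-(prop-1-en-2-yl)hexan-2-ol | C=C(C)[C@H](CCC(C)(C)O)CI | intermediate
11 | triethyl{[(5S)-6-iodo-2-methyl-5-(prop-1-en-2-yl)hexan-2-yl]oxy}silane | C=C(C)[C@H](CCC(C)(C)O[Si](CC)(CC)CC)CI | intermediate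
12 | phloroglucinol | Oc1cc(O)cc(O)c1 | starting material
13 | 3,5-bis(methoxymethoxy)phenol | COCOc1cc(O)cc(OCOC)c1 | intermediate
14 | 3,5-bis(methoxymethoxy)phenyl N,N-diethylcarbamate | CCN(CC)C(=O)Oc1cc(OCOC)cc(OCOC)c1 | intermediate
15 | 2-lithio derivative of 14 (not isolated) | CCN(CC)C(=O)Oc1cc(OCOC)cc(OCOC)c1[Li] | intermediate
16 | 2-iodo-3,5-bis(methoxymethoxy)phenyl N,N-diethylcarbamate | CCN(CC)C(=O)Oc1cc(OCOC)cc(OCOC)c1I | intermediate
17 | alkyllithium from 11 (not isolated) | C=C(C)[C@H](CCC(C)(C)O[Si](CC)(CC)CC)C[Li] | intermediate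
18 | lithium B-alkyl-B-methoxy-9-borabicyclo[3.3.1]nonane borate from 17 (not isolated) | C=C(C)[C@H](CCC(C)(C)O[Si](CC)(CC)CC)C[B-]1(OC)C2CCCC1CCC2.[Li+] | intermediate
19 | 3,5-bis(methoxymethoxy)-2-{(2R)-5-methyl-2-(prop-1-en-2-yl)-5-[(triethylsilyl)oxy]hexyl}phenyl N,N-diethylcarbamate | C=C(C)[C@H](CCC(C)(C)O[Si](CC)(CC)CC)Cc1c(OCOC)cc(OCOC)cc1OC(=O)N(CC)CC | intermediate
20 | 6-lithio derivative of 19 (not isolated) | C=C(C)[C@H](CCC(C)(C)O[Si](CC)(CC)CC)Cc1c(OCOC)cc(OCOC)c([Li])c1OC(=O)N(CC)CC | intermediate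
21 | 2-iodo-3,5-bis(methoxymethoxy)-6-{(2R)-5-methyl-2-(prop-1-en-2-yl)-5-[(triethylsilyl)oxy]hexyl}phenyl N,N-diethylcarbamate | C=C(C)[C@H](CCC(C)(C)O[Si](CC)(CC)CC)Cc1c(OCOC)cc(OCOC)c(I)c1OC(=O)N(CC)CC | intermediate
22 | 2-iodo-3,5-bis(methoxymethoxy)-6-{(2R)-5-methyl-2-(prop-1-en-2-yl)-5-[(triethylsilyl)oxy]hexyl}phenol | C=C(C)[C@H](CCC(C)(C)O[Si](CC)(CC)CC)Cc1c(OCOC)cc(OCOC)c(I)c1O | intermediate
23 | 2,4-dihydroxybenzaldehyde | O=Cc1ccc(O)cc1O | starting material
24 | 2,4-bis(methoxymethoxy)benzaldehyde | O=Cc1ccc(OCOC)cc1OCOC | intermediate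
25 | 1-ethynyl-2,4-bis(methoxymethoxy)benzene | C#Cc1ccc(OCOC)cc1OCOC | intermediate
26 | carbon monoxide | [C-]#[O+] | starting material
27 | o-hydroxyaryl ynone from 22, 25 and 26 (not isolated) | C=C(C)[C@H](CCC(C)(C)O[Si](CC)(CC)CC)Cc1c(OCOC)cc(OCOC)c(C(=O)C#Cc2ccc(OCOC)cc2OCOC)c1O | intermediate
28 | β-(diethylamino)enone from 27 (not isolated) | C=C(C)[C@H](CCC(C)(C)O[Si](CC)(CC)CC)Cc1c(OCOC)cc(OCOC)c(C(=O)C=C(N(CC)CC)c2ccc(OCOC)cc2OCOC)c1O | intermediate
29 | 2-[2,4-bis(methoxymethoxy)phenyl]-5,7-bis(methoxymethoxy)-8-{(2R)-5-methyl-2-(prop-1-en-2-yl)-5-[(triethylsilyl)oxy]hexyl}-4H-chromen-4-one | C=C(C)[C@H](CCC(C)(C)O[Si](CC)(CC)CC)Cc1c(OCOC)cc(OCOC)c2c(=O)cc(-c3ccc(OCOC)cc3OCOC)oc12 | intermediate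
30 | 3-lithio derivative of 29 (not isolated) | C=C(C)[C@H](CCC(C)(C)O[Si](CC)(CC)CC)Cc1c(OCOC)cc(OCOC)c2c(=O)c([Li])c(-c3ccc(OCOC)cc3OCOC)oc12 | intermediate
31 | 3-(dimethoxyboryl) derivative of 29 (not isolated) | C=C(C)[C@H](CCC(C)(C)O[Si](CC)(CC)CC)Cc1c(OCOC)cc(OCOC)c2c(=O)c(B(OC)OC)c(-c3ccc(OCOC)cc3OCOC)oc12 | intermediate
32 | 2-[2,4-bis(methoxymethoxy)phenyl]-3-hydroxy-5,7-bis(methoxymethoxy)-8-{(2R)-5-methyl-2-(prop-1-en-2-yl)-5-[(triethylsilyl)oxy]hexyl}-4H-chromen-4-one | C=C(C)[C@H](CCC(C)(C)O[Si](CC)(CC)CC)Cc1c(OCOC)cc(OCOC)c2c(=O)c(O)c(-c3ccc(OCOC)cc3OCOC)oc12 | intermediate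
33 | 3,5,7,2′,4′-pentakis(trimethylsilyl) ether of 34 (not isolated) | C=C(C)[C@H](CCC(C)(C)O[Si](CC)(CC)CC)Cc1c(O[Si](C)(C)C)cc(O[Si](C)(C)C)c2c(=O)c(O[Si](C)(C)C)c(-c3ccc(O[Si](C)(C)C)cc3O[Si](C)(C)C)oc12 | intermediate
34 | 2-(2,4-dihydroxyphenyl)-3,5,7-trihydroxy-8-{(2R)-5-methyl-2-(prop-1-en-2-yl)-5-[(triethylsilyl)oxy]hexyl}-4H-chromen-4-one | C=C(C)[C@H](CCC(C)(C)O[Si](CC)(CC)CC)Cc1c(O)cc(O)c2c(=O)c(O)c(-c3ccc(O)cc3O)oc12 | intermediate
35 | kushenol G | C=C(C)[C@H](CCC(C)(C)O)Cc1c(O)cc(O)c2c(=O)c(O)c(-c3ccc(O)cc3O)oc12 | target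

**Step count and risks**

Total step count: 18. Longest linear sequence: 13 steps (1–6, 10–12, 15–18).

Steps most likely to fail:

1. Step 15. Oxidative addition and CO insertion at the di-ortho-substituted, electron-rich iodophenoxide may be slow enough that the alkyne couples without CO and closes to a 2-arylbenzofuran, or that the aroylpalladium is captured by diethylamine. The fallback builds the ynone without CO and sets out from 22. O-Allylation (allyl bromide, K2CO3, DMF) should give allyl aryl ether F1. Iodine–magnesium exchange (i-PrMgCl·LiCl, THF, −20 °C) would give arylmagnesium chloride F2, which is added to 3-[2,4-bis(methoxymethoxy)phenyl]prop-2-ynal F3 (from 25 with n-BuLi, then DMF) to give propargylic alcohol F4. MnO2 oxidation would give O-allyl ynone F5. Pd(PPh3)4 in Et2NH/THF then transfers the allyl group to the amine, and the freed phenol cyclises through 27 and enaminone 28 as in step 15. The route is rejoined at flavone 29.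

2. Step 10. Transmetalation of the bulky B-alkyl borate onto the di-ortho-substituted arylpalladium iodide may be slow, so that β-hydride elimination and protodehalogenation take over. The fallback sets out from 11: after the same iodine–lithium exchange to 17, transmetalation with ZnCl2 gives alkylzinc chloride F6, and a Negishi coupling with 16 (Pd-PEPPSI-IPent or Pd2(dba)3/CPhos, THF/NMP, rt → 50 °C) returns to 19.

3. Step 12. Hydroxide attack on a carbamate carbonyl shielded by two ortho substituents may be so slow that forcing conditions strip the TES ether or conversion stays incomplete. The fallback replaces hydrolysis by reductive cleavage: Schwartz's reagent (Cp2Zr(H)Cl, generated from Cp2ZrCl2 and LiAlH(Ot-Bu)3, THF, rt, limited excess and short contact time to spare the 1,1-disubstituted alkene) adds hydride to the carbamate carbonyl and expels the phenoxide. It sets out from 21 and arrives directly at 22 with no new intermediate.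

Further compounds
F1 | step 15 | 1-(allyloxy)-2-iodo-3,5-bis(methoxymethoxy)-6-{(2R)-5-methyl-2-(prop-1-en-2-yl)-5-[(triethylsilyl)oxy]hexyl}benzene | C=C(C)[C@H](CCC(C)(C)O[Si](CC)(CC)CC)Cc1c(OCOC)cc(OCOC)c(I)c1OCC=C
F2 | step 15 | arylmagnesium chloride from F1 | C=C(C)[C@H](CCC(C)(C)O[Si](CC)(CC)CC)Cc1c(OCOC)cc(OCOC)c([Mg]Cl)c1OCC=C
F3 | step 15 | 3-[2,4-bis(methoxymethoxy)phenyl]prop-2-ynal | O=CC#Cc1ccc(OCOC)cc1OCOC
F4 | step 15 | propargylic alcohol from F2 and F3 (both carbinol epimers) | C=C(C)[C@H](CCC(C)(C)O[Si](CC)(CC)CC)Cc1c(OCOC)cc(OCOC)c(C(O)C#Cc2ccc(OCOC)cc2OCOC)c1OCC=C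
F5 | step 15 | O-allyl ynone from F4 | C=C(C)[C@H](CCC(C)(C)O[Si](CC)(CC)CC)Cc1c(OCOC)cc(OCOC)c(C(=O)C#Cc2ccc(OCOC)cc2OCOC)c1OCC=C
F6 | step 10 | {(2S)-5-methyl-2-(prop-1-en-2-yl)-5-[(triethylsilyl)oxy]hexyl}zinc chloride | C=C(C)[C@H](CCC(C)(C)O[Si](CC)(CC)CC)C[Zn]Cl
F0 | step 12 | none | none
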